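**Retrosynthetic overview**
- Target (3S,5R)-syn-1,3-diol ⇐ (5R)-β-hydroxy ketone: a chelation-controlled 1,3-syn reduction sets C3.
- β-Hydroxy ketone ⇐ C4–C5 bond: direct asymmetric enamine aldol of zingerone (methyl terminus) with 3-(4-hydroxy-3,5-dimethoxyphenyl)propanal, using a new organocatalyst; this sets C5.
- The propanal ⇐ sinapaldehyde by C=C hydrogenation.
- No ring is formed: both arenes are bought intact, and no protecting groups are used.

Assumption: chain locants run from the guaiacyl end (C1) to the syringyl end (C7), so the target SMILES is the (3S,5R) syn-diol.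

Catalyst Cat-A (a reagent, not numbered, not counted as a step): (R)-N-[3,3,3-trifluoro-2-hydroxy-2-(trifluoromethyl)propyl]pyrrolidine-2-carboxamide, SMILES O=C(NCC(O)(C(F)(F)F)C(F)(F)F)[C@H]1CCCN1. It is made separately from N-Boc-D-proline and 3-amino-1,1,1-trifluoro-2-(trifluoromethyl)propan-2-ol by amide coupling and Boc removal.

**Route**

Step 1
Reactants: 1 sinapaldehyde [(E)-3-(4-hydroxy-3,5-dimethoxyphenyl)prop-2-enal]
Product: 2 3-(4-hydroxy-3,5-dimethoxyphenyl)propanal
Conditions: H2 (1 atm), 10% Pd/C (5 mol%), Ph2S (1 mol%), EtOAc, rt, stop after 1 equiv H2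
Reagents that add atoms: none
Why: Chemoselective heterogeneous catalytic hydrogenation; sulfide-moderated Pd reduces the conjugated C=C much faster than the aliphatic C=O, the phenol and aryl ethers are inert, and no stereocentre is formed.

Step 2
Reactants: 2 3-(4-hydroxy-3,5-dimethoxyphenyl)propanal; 3 zingerone (vanillylacetone)
Product: 5 (5R)-5-hydroxy-7-(4-hydroxy-3,5-dimethoxyphenyl)-1-(4-hydroxy-3-methoxyphenyl)heptan-3-one, via zingerone enamine 4 (not isolated)
Conditions: Cat-A (10 mol%), 3 in fourfold excess (excess recovered), 2-MeTHF (3 M in 3), −25 °C, 2 added by syringe pump over 12 h, then 48 h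
Reagents that add atoms: none
Why: Proposed new method: a direct enamine aldol through a Houk–List-type transition state, in which the pyrrolidine of the new D-prolinamide Cat-A condenses with 3 at the less hindered methyl side to give enamine 4, while its amide N–H and its acidic, non-nucleophilic (CF3)2C–OH clamp the carbonyl oxygen of 2 so that 4 attacks the si face and sets C5 as R (the mirror image of the re-face attack given by L-proline-type catalysts), after which hydrolysis of the product iminium gives 5 and returns Cat-A to the cycle; this stronger double hydrogen-bond activation at low temperature, with slow addition of 2 and excess 3, is meant to outrun aldehyde self-aldol and dehydration, which so far limit such aldols of α-unbranched aldehydes, and the free phenols are not preorganised next to the enamine and should not override the clamp; the closest known reaction type is the proline/prolinamide–amino-alcohol catalysed aldol of acetone with aldehydes.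

Step 3
Reactants: 5 (5R)-5-hydroxy-7-(4-hydroxy-3,5-dimethoxyphenyl)-1-(4-hydroxy-3-methoxyphenyl)heptan-3-one
Product: 8 (3S,5R)-7-(4-hydroxy-3,5-dimethoxyphenyl)-1-(4-hydroxy-3-methoxyphenyl)heptane-3,5-diol, via O,O-diethylboron chelate of the ketol 6 (not isolated), via sodium cyclic diethylborate of the syn-diol 7 (not isolated)
Conditions: Et2BOMe (3 equiv), THF/MeOH 4:1, −78 °C, 30 min; NaBH4 (2 equiv), −78 °C, 4 h; pH 7 buffer, then MeOH co-evaporation
Reagents that add atoms: none
Why: Narasaka–Prasad reduction; the six-membered boron chelate 6 takes a half-chair with the C5 side chain pseudo-equatorial and external hydride adds axially to give the 1,3-syn diol (new C3 = S next to the untouched 5R), while the phenols borylate only reversibly in methanol and are freed on work-up.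

**Compound list**
1 | sinapaldehyde, (E)-3-(4-hydroxy-3,5-dimethoxyphenyl)prop-2-enal | COc1cc(/C=C/C=O)cc(OC)c1O | starting material
2 | 3-(4-hydroxy-3,5-dimethoxyphenyl)propanal | COc1cc(CCC=O)cc(OC)c1O | intermediate
3 | zingerone (vanillylacetone), 4-(4-hydroxy-3-methoxyphenyl)butan-2-one | COc1cc(CCC(C)=O)ccc1O | starting material
4 | zingerone enamine (terminal enamine of 3 on the pyrrolidine nitrogen of Cat-A), (R)-1-[4-(4-hydroxy-3-methoxyphenyl)but-1-en-2-yl]-N-[3,3,3-trifluoro-2-hydroxy-2-(trifluoromethyl)propyl]pyrrolidine-2-carboxamide | C=C(CCc1ccc(O)c(OC)c1)N1CCC[C@@H]1C(=O)NCC(O)(C(F)(F)F)C(F)(F)F | intermediate (not isolated)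
5 | (5R)-5-hydroxy-7-(4-hydroxy-3,5-dimethoxyphenyl)-1-(4-hydroxy-3-methoxyphenyl)heptan-3-one | COc1cc(CCC(=O)C[C@H](O)CCc2cc(OC)c(O)c(OC)c2)ccc1O | intermediate
6 | O,O-diethylboron chelate of 5 (six-membered ring C5–O–BEt2←O=C3, 5R; phenols drawn free) | CC[B-]1(CC)O[C@H](CCc2cc(OC)c(O)c(OC)c2)CC(CCc2ccc(O)c(OC)c2)=[O+]1 | intermediate (not isolated)
7 | sodium cyclic diethylborate of the (3S,5R)-syn-diol (2,2-diethyl-1,3,2-dioxaborinan-2-uide, ring substituents cis; phenols drawn free) | CC[B-]1(CC)O[C@H](CCc2cc(OC)c(O)c(OC)c2)C[C@H](CCc2ccc(O)c(OC)c2)O1.[Na+] | intermediate (not isolated)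
8 | (3S,5R)-7-(4-hydroxy-3,5-dimethoxyphenyl)-1-(4-hydroxy-3-methoxyphenyl)heptane-3,5-diol | COc1cc(CC[C@H](O)C[C@H](O)CCc2cc(OC)c(O)c(OC)c2)ccc1O | target

**Totals**
Total step count: 3. Longest linear sequence: 3 (1 → 2 → 5 → 8).

**Steps most likely to fail**

1. Step 2 (the proposed new aldol). Risks are low ee with the unbranched aldehyde, aldehyde self-aldol, dehydration to the enone, and catalyst parking as an imidazolidinone. The fallback uses known chemistry only, sets out from 2 and 3, and comes back at 5. A pyrrolidine/AcOH-mediated crossed aldol condensation at the methyl terminus of 3 with 2 gives (E)-1-(4-hydroxy-3-methoxyphenyl)-7-(4-hydroxy-3,5-dimethoxyphenyl)hept-4-en-3-one F2, which is also the by-product expected if the new aldol dehydrates. Primary-amine-catalysed asymmetric epoxidation (9-amino-9-deoxy-epi-cinchona amine·TFA salt, aqueous H2O2, dioxane) then gives (4S,5R)-4,5-epoxy-1-(4-hydroxy-3-methoxyphenyl)-7-(4-hydroxy-3,5-dimethoxyphenyl)heptan-3-one F3. The quinine- or quinidine-derived pseudoenantiomer is chosen, whichever delivers the (4S,5R)-epoxide. Selenolate-mediated reductive cleavage of the Cα–O bond ((PhSe)2, NaBH4, AcOH, EtOH, 0 °C) leaves the C5–O bond untouched and gives 5.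

2. Step 3 (syn reduction with two free phenols). The risk is that phenol borylation erodes chelation and hence the syn:anti ratio, or that boron is hard to strip from the polar product. The fallback sets out from 5 and comes back at 8. BnBr/K2CO3 in DMF at rt alkylates only the two phenols to give (5R)-1-(4-benzyloxy-3-methoxyphenyl)-7-(4-benzyloxy-3,5-dimethoxyphenyl)-5-hydroxyheptan-3-one F4. The same Et2BOMe/NaBH4 reduction, now without competing ArOH, gives (3S,5R)-1-(4-benzyloxy-3-methoxyphenyl)-7-(4-benzyloxy-3,5-dimethoxyphenyl)heptane-3,5-diol F5. Hydrogenolysis (H2, Pd/C, EtOAc/MeOH) then gives 8.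

3. Step 1 (selective C=C hydrogenation). The risk is over-reduction to the saturated alcohol or loss of the sensitive phenolic aldehyde. The fallback sets out from 1 and comes back at 2. NaBH4 1,2-reduction (EtOH, 0 °C) gives sinapyl alcohol, (E)-4-(3-hydroxyprop-1-en-1-yl)-2,6-dimethoxyphenol F1. A redox-neutral Ru-catalysed isomerisation of the allylic alcohol (CpRu(PPh3)2Cl, Et3NH·PF6, dioxane, 80 °C) then gives 2; no H2 is present, so over-reduction cannot occur.

**Further compounds**
F1 | step 1 | sinapyl alcohol, (E)-4-(3-hydroxyprop-1-en-1-yl)-2,6-dimethoxyphenol | COc1cc(/C=C/CO)cc(OC)c1O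
F2 | step 2 | (E)-1-(4-hydroxy-3-methoxyphenyl)-7-(4-hydroxy-3,5-dimethoxyphenyl)hept-4-en-3-one | COc1cc(CCC(=O)/C=C/CCc2cc(OC)c(O)c(OC)c2)ccc1O
F3 | step 2 | (4S,5R)-4,5-epoxy-1-(4-hydroxy-3-methoxyphenyl)-7-(4-hydroxy-3,5-dimethoxyphenyl)heptan-3-one (trans-epoxide) | COc1cc(CCC(=O)[C@H]2O[C@@H]2CCc2cc(OC)c(O)c(OC)c2)ccc1O
F4 | step 3 | (5R)-1-(4-benzyloxy-3-methoxyphenyl)-7-(4-benzyloxy-3,5-dimethoxyphenyl)-5-hydroxyheptan-3-one | COc1cc(CCC(=O)C[C@H](O)CCc2cc(OC)c(OCc3ccccc3)c(OC)c2)ccc1OCc1ccccc1
F5 | step 3 | (3S,5R)-1-(4-benzyloxy-3-methoxyphenyl)-7-(4-benzyloxy-3,5-dimethoxyphenyl)heptane-3,5-diol | COc1cc(CC[C@H](O)C[C@H](O)CCc2cc(OC)c(OCc3ccccc3)c(OC)c2)ccc1OCc1ccccc1
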